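**Plan**

Ring numbering: C1 carries methyl C7, C2 is the vinylic CH, then C3, C4 (carbinol carbon bearing isopropyl), C5 and C6.
Retrosynthesis: cut the ester bond O–C(=O). Move C1=C2 to the exocyclic position C1=C7. Then cut C2–C3 and C5–C6 together, leaving a C3 dielectrophile (C3–C4–C5, with O and isopropyl in place) and a C3 dinucleophile (C2–C1(=C7)–C6).
Enabling feature: C1 and C4 stand para in the six-membered ring, and C4 is stereogenic only because the ring alkene lies on the C2 side and not the C6 side. With the alkene parked at C1=C7, a mirror plane runs through C7, C1, C4 and O, so C2–C3 and C6–C5 become mirror images and one symmetric (3+3) event can make both.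
Forward: Grignard addition to 1,3-dichloroacetone and halohydrin closure give the epichlorohydrin-type unit. Its union with the dianion of isobutene closes the only new ring. The arene is bought as a ring and prenylated twice by Stille coupling, and the two halves are joined last as the ester.
Stereochemistry: the single stereocentre C4 is set by a catalyst-controlled desymmetrizing exo-to-endo alkene isomerization (C2–H chosen over C6–H) and is not touched afterwards.

Key step: step 3

Assumption: both enantiomers of the cobalt ligand are taken as accessible. Which one gives the R alcohol must be fixed by comparing 12 with authentic (R)-(−)-terpinen-4-ol.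

**Route**

Step 1
Reactants: 1 1,3-dichloropropan-2-one; 2 isopropylmagnesium chloride
Product: 4 1-chloro-2-(chloromethyl)-3-methylbutan-2-ol, via chloromagnesium alkoxide 3 (not isolated)
Conditions: LaCl3·2LiCl (1 equiv), THF, −78 to 0 °C; 1 M HCl
Reagents that add atoms: none
Why: In this 1,2-addition of a Grignard reagent to a ketone the lanthanum salt should let addition outrun β-hydride reduction and enolization, the chloro alkoxide should survive at low temperature until the acidic quench, and the product is achiral.

Step 2
Reactants: 4 1-chloro-2-(chloromethyl)-3-methylbutan-2-ol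
Product: 5 2-(chloromethyl)-2-isopropyloxirane (racemic)
Conditions: powdered NaOH, Et2O, 0 °C to rt
Reagents that add atoms: none
Why: Halohydrin ring closure (intramolecular Williamson reaction, 3-exo-tet) should give the 2,2-disubstituted epichlorohydrin, whose stereocentre is left racemic on purpose because step 3 erases it.

Step 3
Reactants: 5 2-(chloromethyl)-2-isopropyloxirane; 6 2-methylpropene (isobutene)
Product: 11 1-isopropyl-4-methylenecyclohexan-1-ol, via dilithio trimethylenemethane dianion 7 (not isolated), via chloro alkoxide allyllithium 8 (not isolated), via relay oxirane allyllithium 9 (not isolated), via lithium alkoxide 10 (not isolated)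
Conditions: 6, n-BuLi (2.1 equiv), TMEDA (2.1 equiv), hexane, 0 °C to rt; THF, −78 °C; 5 added slowly at high dilution, −78 °C to rt; H2O
Reagents that add atoms: none
Why: Proposed new method: dianion 7 should open 5 at its unsubstituted oxirane carbon (first C–C bond) to give 8, whose tertiary alkoxide expels the neighbouring chloride (3-exo-tet) to give the transposed oxirane 9, and the remaining allyllithium terminus then opens 9 at its CH2 carbon (second C–C bond) to give alkoxide 10. The closest known reaction types are the double alkylation of this cross-conjugated dianion with α,ω-dihalides to methylenecycloalkanes and the use of epichlorohydrin as a 1,3-dielectrophile toward sulfone- or dithiane-stabilized carbanions through the same alkoxide-to-oxirane relay; what is new is their combination on a 2,2-disubstituted epichlorohydrin. The six-membered ring closes in the 6-endo-tet mode at the oxirane CH2 (direct 6-exo-tet displacement of chloride in 8 leads to the same 10), while the 5-exo alternative would need substitution at the fully substituted carbon C4 and is shut off. No stereocentre is made: 11 has a mirror plane through C7, C1, C4 and O, so racemic 5 suffices and its stereocentre vanishes. No regioselectivity is needed either, because both allyl termini of 8 and 9 and both CH2 arms of 5 are related by that plane and every order of events converges on 10; the relay also avoids two slow substitutions at neopentyl-type carbons. The selectivity that is needed is ring closure over intermolecular opening of 9, which slow addition of 5 to dilute 7 should secure.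

Step 4
Reactants: 11 1-isopropyl-4-methylenecyclohexan-1-ol
Product: 12 (R)-4-methyl-1-isopropylcyclohex-3-en-1-ol ((R)-terpinen-4-ol)
Conditions: CoCl2·L* (L* = enantiopure tridentate N,N,P pincer ligand, 5 mol %), NaBHEt3 (10 mol %), toluene, rt; catalyst activated before 11 is added
Reagents that add atoms: none
Why: In this desymmetrizing exo-to-endo alkene isomerization by a chiral cobalt hydride (a reaction type known for 4-substituted methylenecyclohexanes), Co–H adds to C1=C7 with cobalt at C1, β-hydride elimination then takes a hydrogen from one of the two enantiotopic ring CH2 groups (C2, not C6) as selected by the ligand pocket on the chair with equatorial isopropyl, which makes C4 the R stereocentre, and the trisubstituted product should not re-insert and so should not racemize.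

Step 5
Reactants: 13 methyl 4-hydroxy-3,5-diiodobenzoate
Product: 14 methyl 3,5-diiodo-4-methoxybenzoate
Conditions: MeI, K2CO3, DMF, rt
Reagents that add atoms: iodomethane, IC
Why: Williamson O-methylation of a phenol made acidic by two ortho iodines and a para ester should proceed cleanly despite the flanking halogens.

Step 6
Reactants: 14 methyl 3,5-diiodo-4-methoxybenzoate; 15 tributyl(3-methylbut-2-en-1-yl)stannane
Product: 16 methyl 4-methoxy-3,5-bis(3-methylbut-2-en-1-yl)benzoate
Conditions: 15 (2.4 equiv), Pd(PPh3)4 (10 mol %), DMF, 90 °C
Reagents that add atoms: none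
Why: In this twofold Stille coupling zerovalent palladium inserts into each C–I bond, and after transmetalation reductive elimination at the unsubstituted allyl terminus should give the linear prenyl groups with the ester untouched.

Step 7
Reactants: 16 methyl 4-methoxy-3,5-bis(3-methylbut-2-en-1-yl)benzoate
Product: 18 4-methoxy-3,5-bis(3-methylbut-2-en-1-yl)benzoic acid, via lithium carboxylate 17 (not isolated)
Conditions: LiOH, THF/MeOH/H2O, 50 °C; cold 1 M HCl to pH 3
Reagents that add atoms: lithium hydroxide, [Li+].[OH-]
Why: Saponification of an unhindered methyl benzoate followed by brief cold acidification should leave the aryl methyl ether and the prenyl alkenes intact.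

Step 8
Reactants: 18 4-methoxy-3,5-bis(3-methylbut-2-en-1-yl)benzoic acid
Product: 19 1-[4-methoxy-3,5-bis(3-methylbut-2-en-1-yl)benzoyl]imidazole
Conditions: 1,1'-carbonyldiimidazole (1.1 equiv), THF, rt
Reagents that add atoms: 1,1'-carbonyldiimidazole, O=C(n1ccnc1)n1ccnc1
Why: Activation as the N-acylimidazole takes place under neutral conditions, so no hydrogen chloride is present that could add to the prenyl alkenes.

Step 9
Reactants: 12 (R)-terpinen-4-ol; 19 1-[4-methoxy-3,5-bis(3-methylbut-2-en-1-yl)benzoyl]imidazole
Product: 21 (1R)-4-methyl-1-isopropylcyclohex-3-en-1-yl 4-methoxy-3,5-bis(3-methylbut-2-en-1-yl)benzoate, via lithium (R)-terpinen-4-olate 20 (not isolated)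
Conditions: 12, n-BuLi (1.0 equiv), THF, −78 to 0 °C; then 19, 0 to 40 °C; H2O
Reagents that add atoms: none
Why: Acyl transfer from an N-acylimidazole to a preformed lithium tert-alkoxide (imidazolide ester synthesis) should overcome the low nucleophilicity of the hindered alcohol without acid, which spares all alkenes and excludes ionization at C4, and the R configuration is retained because only the O–H bond reacts.

**Compound list**

1 | 1,3-dichloropropan-2-one | O=C(CCl)CCl | starting material
2 | isopropylmagnesium chloride | CC(C)[Mg]Cl | starting material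
3 | chloromagnesium 1-chloro-2-(chloromethyl)-3-methylbutan-2-olate | CC(C)C(CCl)(CCl)O[Mg]Cl | intermediate
4 | 1-chloro-2-(chloromethyl)-3-methylbutan-2-ol | CC(C)C(O)(CCl)CCl | intermediate
5 | 2-(chloromethyl)-2-isopropyloxirane, racemic | CC(C)C1(CCl)CO1 | intermediate
6 | 2-methylpropene | CC(C)=C | starting material
7 | 1,3-dilithio-2-methylenepropane | [Li]CC(=C)C[Li] | intermediate
8 | dilithium salt of 1-chloro-2-isopropyl-5-(lithiomethyl)hex-5-en-2-ol, racemic | [Li]CC(=C)CCC(CCl)(O[Li])C(C)C | intermediate
9 | 2-isopropyl-2-[3-(lithiomethyl)but-3-en-1-yl]oxirane, racemic | [Li]CC(=C)CCC1(C(C)C)CO1 | intermediate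
10 | lithium 1-isopropyl-4-methylenecyclohexan-1-olate | [Li]OC1(C(C)C)CCC(=C)CC1 | intermediate
11 | 1-isopropyl-4-methylenecyclohexan-1-ol (achiral) | OC1(C(C)C)CCC(=C)CC1 | intermediate
12 | (R)-4-methyl-1-isopropylcyclohex-3-en-1-ol | O[C@@]1(C(C)C)CC=C(C)CC1 | intermediate
13 | methyl 4-hydroxy-3,5-diiodobenzoate | COC(=O)c1cc(I)c(O)c(I)c1 | starting material
14 | methyl 3,5-diiodo-4-methoxybenzoate | COC(=O)c1cc(I)c(OC)c(I)c1 | intermediate
15 | tributyl(3-methylbut-2-en-1-yl)stannane | CCCC[Sn](CCCC)(CCCC)CC=C(C)C | starting material
16 | methyl 4-methoxy-3,5-bis(3-methylbut-2-en-1-yl)benzoate | COC(=O)c1cc(CC=C(C)C)c(OC)c(CC=C(C)C)c1 | intermediate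
17 | lithium 4-methoxy-3,5-bis(3-methylbut-2-en-1-yl)benzoate | [Li+].[O-]C(=O)c1cc(CC=C(C)C)c(OC)c(CC=C(C)C)c1 | intermediate
18 | 4-methoxy-3,5-bis(3-methylbut-2-en-1-yl)benzoic acid | OC(=O)c1cc(CC=C(C)C)c(OC)c(CC=C(C)C)c1 | intermediate
19 | 1-[4-methoxy-3,5-bis(3-methylbut-2-en-1-yl)benzoyl]imidazole | O=C(c1cc(CC=C(C)C)c(OC)c(CC=C(C)C)c1)n1ccnc1 | intermediate
20 | lithium (R)-4-methyl-1-isopropylcyclohex-3-en-1-olate | [Li]O[C@@]1(C(C)C)CC=C(C)CC1 | intermediate
21 | (1R)-4-methyl-1-isopropylcyclohex-3-en-1-yl 4-methoxy-3,5-bis(3-methylbut-2-en-1-yl)benzoate | COc1c(CC=C(C)C)cc(C(=O)O[C@@]2(C(C)C)CC=C(C)CC2)cc1CC=C(C)C | target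

**Step count**

Total step count: 9.
Longest linear sequence: 5 steps (1, 2, 3, 4, 9). The arene branch (5, 6, 7, 8, 9) is equally long.

**Steps most likely to fail**

Step 3 (labelled step).
- Risks: intermolecular opening of the relay oxirane may lead to oligomers. Proton transfer from the oxirane side chain to the allyllithium may isomerize the oxirane to an allylic alcohol. Incomplete dimetalation may stop the sequence after the first bond.
- Fallback (sets out from 2, comes back at 11): 2 is added in THF at 0 °C, in the presence of LaCl3·2LiCl, to purchased 4-methylenecyclohexan-1-one F1. After an acidic quench this plain 1,2-addition should give 11 directly. The ring is then bought rather than built.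

Step 4.
- Risks: the two enantiotopic CH2 groups may be poorly discriminated. Re-insertion of the product may cause slow racemization. The free hydroxyl group may deactivate the hydride.
- Fallback (sets out from 11, comes back at 12): 11 is silylated (Et3SiOTf, 2,6-lutidine) to triethyl[(1-isopropyl-4-methylenecyclohexyl)oxy]silane F2. Ozonolysis (O3, then Me2S) gives 4-isopropyl-4-(triethylsilyloxy)cyclohexan-1-one F3. Desymmetrizing deprotonation with enantiopure lithium bis(1-phenylethyl)amide and LiCl in THF at −78 °C, followed by trapping with diphenyl chlorophosphate, should give (R)-4-isopropyl-4-(triethylsilyloxy)cyclohex-1-en-1-yl diphenyl phosphate F4. Cross-coupling with AlMe3 and Pd(PPh3)4 installs C7 and gives (R)-triethyl[(4-methyl-1-isopropylcyclohex-3-en-1-yl)oxy]silane F5. Bu4NF then releases 12.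

Step 9.
- Risk: acyl transfer may be sluggish because the isopropyl group shields the alkoxide, so that 19 is merely hydrolysed on work-up.
- Fallback (sets out from 14 and 12, comes back at 21): 14 is saponified to 3,5-diiodo-4-methoxybenzoic acid F6. With no alkene present, F6 can be converted with oxalyl chloride and catalytic DMF into the more reactive 3,5-diiodo-4-methoxybenzoyl chloride F7. Alkoxide 20, made from 12 and n-BuLi, is acylated with F7 to give (1R)-4-methyl-1-isopropylcyclohex-3-en-1-yl 3,5-diiodo-4-methoxybenzoate F8. The twofold Stille coupling with 15 under the conditions of step 6 is then carried out last and gives 21.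

**Further compounds**

F1 | step 3 | 4-methylenecyclohexan-1-one | C=C1CCC(=O)CC1
F2 | step 4 | triethyl[(1-isopropyl-4-methylenecyclohexyl)oxy]silane | CC[Si](CC)(CC)OC1(C(C)C)CCC(=C)CC1
F3 | step 4 | 4-isopropyl-4-(triethylsilyloxy)cyclohexan-1-one | CC[Si](CC)(CC)OC1(C(C)C)CCC(=O)CC1
F4 | step 4 | (R)-4-isopropyl-4-(triethylsilyloxy)cyclohex-1-en-1-yl diphenyl phosphate | CC[Si](CC)(CC)O[C@@]1(C(C)C)CC=C(OP(=O)(Oc2ccccc2)Oc2ccccc2)CC1
F5 | step 4 | (R)-triethyl[(4-methyl-1-isopropylcyclohex-3-en-1-yl)oxy]silane | CC[Si](CC)(CC)O[C@@]1(C(C)C)CC=C(C)CC1
F6 | step 9 | 3,5-diiodo-4-methoxybenzoic acid | OC(=O)c1cc(I)c(OC)c(I)c1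
F7 | step 9 | 3,5-diiodo-4-methoxybenzoyl chloride | ClC(=O)c1cc(I)c(OC)c(I)c1
F8 | step 9 | (1R)-4-methyl-1-isopropylcyclohex-3-en-1-yl 3,5-diiodo-4-methoxybenzoate | COc1c(I)cc(C(=O)O[C@@]2(C(C)C)CC=C(C)CC2)cc1I
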